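**Plan** (1-benzoxepine numbering of the core: O1, C2–C5, C5a, C6–C9, C9a)
- Retrosynthesis: the C2 bromomethylidene goes back to a lactone C2=O, the 3,4-epoxide to a 3-hydroxy-4-ketone, and C7–Br to a C7 oxygen. The resulting β-keto lactone is cut at O1–C2 and C9a–C5a in one operation; the open chain is then cut at C5a=C5 (vinylogous aldol/elimination) and C6–C7 (aldol).
- Enabling feature: O1 sits on the quaternary fusion carbon C9a, and the other fusion carbon C5a is linked to the enol-ether carbon C2 by the run C5a–C5–C4–C3–C2 with C4 oxygenated. A methyl ketone at C9a can therefore be inserted as its ketyl (radical at carbon, anion at oxygen) between the alkene end (C5a) and the acyl end (C2) of a 3-oxopent-4-enoyl unit masked as a 6-alkenyl-1,3-dioxin-4-one.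
- Forward order: open chain → ring A (cyclohexane, C9a–C5a) and ring B (oxepane lactone, O1–C2) closed together → α-epoxide → C7 bromide → bromomethylidene.
- Stereochemistry: C7 from an enantioselective Mukaiyama aldol; C9a and C5a from the chair transition state of the ketyl cyclisation, steered by the equatorial C7 silyloxy group; C3 by hydroxylation anti to the axial 9a-methyl; C4 by hydroxyl-directed reduction and SN2 epoxide closure; C7–Br by oxidation, equatorial hydride delivery and SN2 inversion; the E alkene by removal of the bromine cis to O1.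

Key step: step 7

Remark: the tetramethyl dioxinone used in step 4 is taken to be purchasable, and D-configured N-tosylvaline is taken to be the promoter enantiomer that gives the 3S aldol.

Step 1
Reactants: 1 pent-4-enal; 2 1-methoxy-2-methyl-1-(trimethylsilyloxy)prop-1-ene
Product: 3 methyl (3S)-3-hydroxy-2,2-dimethylhept-6-enoate
Conditions: N-Ts-D-valine, BH3·THF (1 equiv each), CH2Cl2, −78 °C; aq. NaHCO3
Reagents that add atoms: none
Why: The oxazaborolidinone-promoted enantioselective Mukaiyama aldol (Kiyooka aldol) of an isobutyrate silyl ketene acetal with an unbranched aldehyde should build the gem-dimethyl carbon (later C6) and set the 3S carbinol (later C7) by attack on the aldehyde face left open in the chiral acyloxyborane complex.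

Step 2
Reactants: 3 methyl (3S)-3-hydroxy-2,2-dimethylhept-6-enoate
Product: 4 methyl (3S)-3-[(tert-butyldimethylsilyl)oxy]-2,2-dimethylhept-6-enoate
Conditions: TBSOTf, 2,6-lutidine, CH2Cl2, 0 °C
Reagents that add atoms: tert-butyldimethylsilyl triflate, CC(C)(C)[Si](C)(C)OS(=O)(=O)C(F)(F)F
Why: Silylation of a hindered secondary alcohol with the silyl triflate is standard and touches no stereocenter.

Step 3
Reactants: 4 methyl (3S)-3-[(tert-butyldimethylsilyl)oxy]-2,2-dimethylhept-6-enoate
Product: 5 (3S)-3-[(tert-butyldimethylsilyl)oxy]-2,2-dimethylhept-6-enal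
Conditions: i-Bu2AlH (DIBAL-H, 1.1 equiv), CH2Cl2, −78 °C; Rochelle salt work-up
Reagents that add atoms: none
Why: In this partial ester reduction the tetrahedral aluminium hemiacetal of the hindered α,α-dimethyl ester should survive at −78 °C and release the aldehyde only on work-up.

Step 4
Reactants: 5 (3S)-3-[(tert-butyldimethylsilyl)oxy]-2,2-dimethylhept-6-enal; 6 2,2,5,6-tetramethyl-4H-1,3-dioxin-4-one
Product: 7 6-[(4S)-4-[(tert-butyldimethylsilyl)oxy]-2-hydroxy-3,3-dimethyloct-7-en-1-yl]-2,2,5-trimethyl-4H-1,3-dioxin-4-one (both epimers at the new carbinol)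
Conditions: LiN(i-Pr)2 (LDA), THF, −78 °C, then 5; aq. work-up
Reagents that add atoms: none
Why: In this vinylogous aldol addition the lithium dienolate of the dioxinone (5-position blocked by methyl) should attack the non-enolisable aldehyde through its exocyclic γ-carbon, and the epimeric carbinol is removed in the next step.

Step 5
Reactants: 7 6-[(4S)-4-[(tert-butyldimethylsilyl)oxy]-2-hydroxy-3,3-dimethyloct-7-en-1-yl]-2,2,5-trimethyl-4H-1,3-dioxin-4-one
Product: 9 6-[(1E,4S)-4-[(tert-butyldimethylsilyl)oxy]-3,3-dimethylocta-1,7-dien-1-yl]-2,2,5-trimethyl-4H-1,3-dioxin-4-one, via mesylate 8 (not isolated)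
Conditions: MsCl, Et3N, CH2Cl2, 0 °C; then DBU, 25 °C
Reagents that add atoms: none
Why: Mesylation followed by E1cB elimination through the dioxinone dienolate should give only the conjugated E alkene, because the other neighbour of the carbinol is quaternary and the tert-alkyl group avoids the ring.

Step 6
Reactants: 9 6-[(1E,4S)-4-[(tert-butyldimethylsilyl)oxy]-3,3-dimethylocta-1,7-dien-1-yl]-2,2,5-trimethyl-4H-1,3-dioxin-4-one
Product: 10 6-[(1E,4S)-4-[(tert-butyldimethylsilyl)oxy]-3,3-dimethyl-7-oxooct-1-en-1-yl]-2,2,5-trimethyl-4H-1,3-dioxin-4-one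
Conditions: PdCl2 (10 mol%), CuCl, O2 (1 atm), DMF/H2O, 25 °C
Reagents that add atoms: water, O
Why: The Tsuji–Wacker oxidation should convert the unhindered terminal alkene into the methyl ketone with Markovnikov selectivity and leave the electron-poor conjugated alkene alone.

Step 7
Reactants: 10 6-[(1E,4S)-4-[(tert-butyldimethylsilyl)oxy]-3,3-dimethyl-7-oxooct-1-en-1-yl]-2,2,5-trimethyl-4H-1,3-dioxin-4-one
Product: 12 (5aS,7S,9aS)-7-[(tert-butyldimethylsilyl)oxy]-3,6,6,9a-tetramethyl-5a,6,7,8,9,9a-hexahydro-1-benzoxepine-2,4(3H,5H)-dione, via hydroxy dioxinone 11 (not isolated)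
Conditions: SmI2 (2.5 equiv), HMPA, t-BuOH (2 equiv), THF (0.01 M), −78 °C, then 25 °C
Reagents that add atoms: none
Why: Proposed new method: SmI2–HMPA reduces the methyl ketone to its ketyl, which adds 6-exo-trig to the distal carbon of the alkenyl dioxinone (a vinylogous acceptor); a second electron gives the samarium dienolate, t-BuOH protonates it at the γ-carbon, and the tertiary samarium alkoxide now held next to the dioxinone attacks its carbonyl and expels acetone, so that C9a–C5a and O1–C2 arise in one flask. The closest known reaction type is the SmI2 ketyl–olefin cyclisation of keto enoates with in situ γ-lactonisation, combined with the known opening of 1,3-dioxin-4-ones by alkoxides (or by heat through the acylketene) to β-keto esters and lactones. Ring A closes by 6-exo-trig radical addition and ring B by acyl substitution at the dioxinone carbonyl (7-exo-trig at C2). C9a and C5a are set in a chair transition state in which the bulky HMPA-solvated samarium-oxygen and the alkenyl chain are both pseudo-equatorial and anti (trans hydroxyl/side chain, hence the trans ring fusion), and the equatorial 7-silyloxy group decides which of the two mirror-related chairs is used; C3 stays epimerisable and is fixed in step 8. The step needs cyclisation to outrun simple reduction of the ketone or of the dienyl dioxinone, and attack at the distal alkene carbon: HMPA, high dilution and t-BuOH as the only proton source favour the former, and the six- against eight-membered ring size secures the latter.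

Step 8
Reactants: 12 (5aS,7S,9aS)-7-[(tert-butyldimethylsilyl)oxy]-3,6,6,9a-tetramethyl-5a,6,7,8,9,9a-hexahydro-1-benzoxepine-2,4(3H,5H)-dione
Product: 13 (3R,5aS,7S,9aS)-7-[(tert-butyldimethylsilyl)oxy]-3-hydroxy-3,6,6,9a-tetramethyl-5a,6,7,8,9,9a-hexahydro-1-benzoxepine-2,4(3H,5H)-dione
Conditions: dimethyldioxirane, acetone, 0 °C
Reagents that add atoms: dimethyldioxirane, CC1(C)OO1
Why: Electrophilic α-hydroxylation of the enol of the β-keto lactone (Rubottom-type oxidation of a 1,3-dicarbonyl) should occur at C3 from the α-face, because the axial 9a-methyl group screens the β-face of ring B, which sets 3R.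

Step 9
Reactants: 13 (3R,5aS,7S,9aS)-7-[(tert-butyldimethylsilyl)oxy]-3-hydroxy-3,6,6,9a-tetramethyl-5a,6,7,8,9,9a-hexahydro-1-benzoxepine-2,4(3H,5H)-dione
Product: 14 (3R,4S,5aS,7S,9aS)-7-[(tert-butyldimethylsilyl)oxy]-3,4-dihydroxy-3,6,6,9a-tetramethyloctahydro-1-benzoxepin-2(3H)-one
Conditions: Me4NBH(OAc)3, MeCN/AcOH, −30 °C
Reagents that add atoms: none
Why: In this hydroxyl-directed reduction the triacetoxyborohydride should bind the tertiary 3-hydroxyl and deliver hydride intramolecularly to the α-face of the C4 ketone, giving the trans-3,4-diol (4S) and leaving the lactone alone.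

Step 10
Reactants: 14 (3R,4S,5aS,7S,9aS)-7-[(tert-butyldimethylsilyl)oxy]-3,4-dihydroxy-3,6,6,9a-tetramethyloctahydro-1-benzoxepin-2(3H)-one
Product: 16 (3R,4R,5aS,7S,9aS)-7-[(tert-butyldimethylsilyl)oxy]-3,4-epoxy-3,6,6,9a-tetramethyloctahydro-1-benzoxepin-2(3H)-one, via 4-mesylate 15 (not isolated)
Conditions: MsCl, Et3N, CH2Cl2, −20 °C; then DBU, toluene, 60 °C
Reagents that add atoms: none
Why: Selective mesylation of the secondary 4-hydroxyl and intramolecular Williamson displacement by the tertiary 3-alkoxide (3-exo-tet SN2 with inversion at C4) should give the α-epoxide with 3R,4R configuration.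

Step 11
Reactants: 16 (3R,4R,5aS,7S,9aS)-7-[(tert-butyldimethylsilyl)oxy]-3,4-epoxy-3,6,6,9a-tetramethyloctahydro-1-benzoxepin-2(3H)-one
Product: 17 (3R,4R,5aS,7S,9aS)-3,4-epoxy-7-hydroxy-3,6,6,9a-tetramethyloctahydro-1-benzoxepin-2(3H)-one
Conditions: tetrabutylammonium fluoride, THF, 25 °C
Reagents that add atoms: none
Why: Fluoride-mediated desilylation is driven by the Si–F bond and touches no stereocenter.

Step 12
Reactants: 17 (3R,4R,5aS,7S,9aS)-3,4-epoxy-7-hydroxy-3,6,6,9a-tetramethyloctahydro-1-benzoxepin-2(3H)-one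
Product: 18 (3R,4R,5aS,9aS)-3,4-epoxy-3,6,6,9a-tetramethylhexahydro-1-benzoxepine-2,7(3H,8H)-dione
Conditions: Dess–Martin periodinane, pyridine, CH2Cl2, 25 °C
Reagents that add atoms: none
Why: Dess–Martin oxidation of the secondary alcohol runs under near-neutral conditions that should spare the epoxy lactone.

Step 13
Reactants: 18 (3R,4R,5aS,9aS)-3,4-epoxy-3,6,6,9a-tetramethylhexahydro-1-benzoxepine-2,7(3H,8H)-dione
Product: 19 (3R,4R,5aS,7R,9aS)-3,4-epoxy-7-hydroxy-3,6,6,9a-tetramethyloctahydro-1-benzoxepin-2(3H)-one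
Conditions: LiBH(s-Bu)3 (L-Selectride), THF, −78 °C
Reagents that add atoms: none
Why: In this hindered trialkylborohydride reduction the hydride should approach the cyclohexanone next to the gem-dimethyl carbon from the equatorial direction and give the axial 7R alcohol, while the hindered lactone is left at −78 °C.

Step 14
Reactants: 19 (3R,4R,5aS,7R,9aS)-3,4-epoxy-7-hydroxy-3,6,6,9a-tetramethyloctahydro-1-benzoxepin-2(3H)-one
Product: 20 (3R,4R,5aS,7S,9aS)-7-bromo-3,4-epoxy-3,6,6,9a-tetramethyloctahydro-1-benzoxepin-2(3H)-one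
Conditions: PPh3, CBr4, toluene, 60 °C
Reagents that add atoms: carbon tetrabromide, BrC(Br)(Br)Br
Why: In the Appel bromination, SN2 displacement of the axial alkoxyphosphonium group by bromide with inversion should give the equatorial 7S bromide.

Step 15
Reactants: 20 (3R,4R,5aS,7S,9aS)-7-bromo-3,4-epoxy-3,6,6,9a-tetramethyloctahydro-1-benzoxepin-2(3H)-one
Product: 21 (3R,4R,5aS,7S,9aS)-7-bromo-2-(dibromomethylidene)-3,4-epoxy-3,6,6,9a-tetramethyldecahydro-1-benzoxepine
Conditions: PPh3 (4 equiv), CBr4 (2 equiv), toluene, 110 °C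
Reagents that add atoms: carbon tetrabromide, BrC(Br)(Br)Br
Why: Ramirez-type dibromomethylenation (Wittig reaction of Ph3P=CBr2 with a lactone carbonyl, as known for sugar lactones) should turn the lactone C=O into the dibromo ketene acetal without touching a stereocenter.

Step 16
Reactants: 21 (3R,4R,5aS,7S,9aS)-7-bromo-2-(dibromomethylidene)-3,4-epoxy-3,6,6,9a-tetramethyldecahydro-1-benzoxepine
Product: 22 (2E,3R,4R,5aS,7S,9aS)-7-bromo-2-(bromomethylidene)-3,4-epoxy-3,6,6,9a-tetramethyldecahydro-1-benzoxepine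
Conditions: Pd(PPh3)4 (5 mol%), Bu3SnH (1.1 equiv), toluene, 25 °C, dark
Reagents that add atoms: none
Why: In this palladium-catalysed hydrodebromination of a 1,1-dibromoalkene, oxidative addition should occur at the less hindered C–Br bond cis to O1 (trans to the quaternary C3), and hydride transfer from tin with retention should leave the bromine cis to C3, which is the 2E geometry.

**Compound list**
1 | pent-4-enal | C=CCCC=O | starting material
2 | 1-methoxy-2-methyl-1-(trimethylsilyloxy)prop-1-ene | COC(O[Si](C)(C)C)=C(C)C | starting material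
3 | methyl (3S)-3-hydroxy-2,2-dimethylhept-6-enoate | C=CCC[C@H](O)C(C)(C)C(=O)OC | intermediate
4 | methyl (3S)-3-[(tert-butyldimethylsilyl)oxy]-2,2-dimethylhept-6-enoate | C=CCC[C@H](O[Si](C)(C)C(C)(C)C)C(C)(C)C(=O)OC | intermediate
5 | (3S)-3-[(tert-butyldimethylsilyl)oxy]-2,2-dimethylhept-6-enal | C=CCC[C@H](O[Si](C)(C)C(C)(C)C)C(C)(C)C=O | intermediate
6 | 2,2,5,6-tetramethyl-4H-1,3-dioxin-4-one | CC1=C(C)C(=O)OC(C)(C)O1 | starting material
7 | 6-[(4S)-4-[(tert-butyldimethylsilyl)oxy]-2-hydroxy-3,3-dimethyloct-7-en-1-yl]-2,2,5-trimethyl-4H-1,3-dioxin-4-one (both carbinol epimers) | C=CCC[C@H](O[Si](C)(C)C(C)(C)C)C(C)(C)C(O)CC1=C(C)C(=O)OC(C)(C)O1 | intermediate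
8 | 2-methanesulfonate of 7 | C=CCC[C@H](O[Si](C)(C)C(C)(C)C)C(C)(C)C(OS(C)(=O)=O)CC1=C(C)C(=O)OC(C)(C)O1 | intermediate (not isolated)
9 | 6-[(1E,4S)-4-[(tert-butyldimethylsilyl)oxy]-3,3-dimethylocta-1,7-dien-1-yl]-2,2,5-trimethyl-4H-1,3-dioxin-4-one | C=CCC[C@H](O[Si](C)(C)C(C)(C)C)C(C)(C)/C=C/C1=C(C)C(=O)OC(C)(C)O1 | intermediate
10 | 6-[(1E,4S)-4-[(tert-butyldimethylsilyl)oxy]-3,3-dimethyl-7-oxooct-1-en-1-yl]-2,2,5-trimethyl-4H-1,3-dioxin-4-one | CC(=O)CC[C@H](O[Si](C)(C)C(C)(C)C)C(C)(C)/C=C/C1=C(C)C(=O)OC(C)(C)O1 | intermediate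
11 | 6-{[(1S,2S,5S)-5-[(tert-butyldimethylsilyl)oxy]-2-hydroxy-2,6,6-trimethylcyclohexyl]methyl}-2,2,5-trimethyl-4H-1,3-dioxin-4-one (present as its samarium alkoxide) | CC1(C)[C@@H](O[Si](C)(C)C(C)(C)C)CC[C@](C)(O)[C@H]1CC2=C(C)C(=O)OC(C)(C)O2 | intermediate (not isolated)
12 | (5aS,7S,9aS)-7-[(tert-butyldimethylsilyl)oxy]-3,6,6,9a-tetramethyl-5a,6,7,8,9,9a-hexahydro-1-benzoxepine-2,4(3H,5H)-dione (trans-fused; C3 epimers) | CC1(C)[C@@H](O[Si](C)(C)C(C)(C)C)CC[C@]2(C)OC(=O)C(C)C(=O)C[C@@H]12 | intermediate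
13 | (3R,5aS,7S,9aS)-7-[(tert-butyldimethylsilyl)oxy]-3-hydroxy-3,6,6,9a-tetramethyl-5a,6,7,8,9,9a-hexahydro-1-benzoxepine-2,4(3H,5H)-dione | CC1(C)[C@@H](O[Si](C)(C)C(C)(C)C)CC[C@]2(C)OC(=O)[C@](C)(O)C(=O)C[C@@H]12 | intermediate
14 | (3R,4S,5aS,7S,9aS)-7-[(tert-butyldimethylsilyl)oxy]-3,4-dihydroxy-3,6,6,9a-tetramethyloctahydro-1-benzoxepin-2(3H)-one | CC1(C)[C@@H](O[Si](C)(C)C(C)(C)C)CC[C@]2(C)OC(=O)[C@](C)(O)[C@@H](O)C[C@@H]12 | intermediate
15 | 4-methanesulfonate of 14 | CC1(C)[C@@H](O[Si](C)(C)C(C)(C)C)CC[C@]2(C)OC(=O)[C@](C)(O)[C@@H](OS(C)(=O)=O)C[C@@H]12 | intermediate (not isolated)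
16 | (3R,4R,5aS,7S,9aS)-7-[(tert-butyldimethylsilyl)oxy]-3,4-epoxy-3,6,6,9a-tetramethyloctahydro-1-benzoxepin-2(3H)-one (α-epoxide) | CC1(C)[C@@H](O[Si](C)(C)C(C)(C)C)CC[C@]2(C)OC(=O)[C@]3(C)O[C@@H]3C[C@@H]12 | intermediate
17 | (3R,4R,5aS,7S,9aS)-3,4-epoxy-7-hydroxy-3,6,6,9a-tetramethyloctahydro-1-benzoxepin-2(3H)-one (equatorial alcohol) | CC1(C)[C@@H](O)CC[C@]2(C)OC(=O)[C@]3(C)O[C@@H]3C[C@@H]12 | intermediate
18 | (3R,4R,5aS,9aS)-3,4-epoxy-3,6,6,9a-tetramethylhexahydro-1-benzoxepine-2,7(3H,8H)-dione | CC1(C)C(=O)CC[C@]2(C)OC(=O)[C@]3(C)O[C@@H]3C[C@@H]12 | intermediate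
19 | (3R,4R,5aS,7R,9aS)-3,4-epoxy-7-hydroxy-3,6,6,9a-tetramethyloctahydro-1-benzoxepin-2(3H)-one (axial alcohol) | CC1(C)[C@H](O)CC[C@]2(C)OC(=O)[C@]3(C)O[C@@H]3C[C@@H]12 | intermediate
20 | (3R,4R,5aS,7S,9aS)-7-bromo-3,4-epoxy-3,6,6,9a-tetramethyloctahydro-1-benzoxepin-2(3H)-one | CC1(C)[C@@H](Br)CC[C@]2(C)OC(=O)[C@]3(C)O[C@@H]3C[C@@H]12 | intermediate
21 | (3R,4R,5aS,7S,9aS)-7-bromo-2-(dibromomethylidene)-3,4-epoxy-3,6,6,9a-tetramethyldecahydro-1-benzoxepine | CC1(C)[C@@H](Br)CC[C@]2(C)OC(=C(Br)Br)[C@]3(C)O[C@@H]3C[C@@H]12 | intermediate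
22 | (2E,3R,4R,5aS,7S,9aS)-7-bromo-2-(bromomethylidene)-3,4-epoxy-3,6,6,9a-tetramethyldecahydro-1-benzoxepine | CC1(C)[C@@H](Br)CC[C@]2(C)O/C(=C/Br)[C@]3(C)O[C@@H]3C[C@@H]12 | target

Total step count: 16. Longest linear sequence: 16 steps (from pent-4-enal).

**Steps most likely to fail**

Step 7 (labelled step). The samarium alkoxide may fail to open the dioxinone before work-up, or reduction of the ketone or of the dienyl dioxinone without ring closure may compete. Fallback with known chemistry: set out from 10, run the SmI2–HMPA–t-BuOH ketyl–olefin cyclisation at −78 °C and quench cold with AcOH so that the hydroxy dioxinone 11 is isolated (no compound outside the list, F0). Then heat 11 in toluene at 110 °C: retro-[4+2] loss of acetone gives the acylketene, which the tertiary hydroxyl should trap (acylketene lactonisation). The route is rejoined at 12.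

Step 15. Wittig-type attack on the lactone carbonyl, which is flanked by a tertiary alkoxy carbon and a quaternary epoxide carbon, may be too slow, and phosphonium bromide species may open the epoxide. Fallback: set out from 20 and methylenate the lactone with Cp2TiMe2 (toluene, 70 °C) to the 2-methylidene enol ether F1. Brominate F1 with NBS and 2,6-lutidine (bromo-oxocarbenium ion, then loss of a proton) to the monobromo enol ether F2, a mixture of alkene isomers. A second NBS/2,6-lutidine treatment should give the dibromide, and the route is rejoined at 21.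

Step 16. Site selection between the two vinylic C–Br bonds may be poor (giving the 2Z isomer or double reduction), and a radical chain may reduce the secondary alkyl bromide. Fallback: set out from 21 and carry out a bromine–magnesium exchange with i-PrMgCl·LiCl in THF at −78 °C. Chelation to O1 should direct the exchange to the bromine cis to the ring oxygen and give the α-bromoalkenylmagnesium chloride F3. Protonation with MeOH at −78 °C with retention should then give 22.

Further compounds
F0 | step 7 | none | none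
F1 | step 15 | (3R,4R,5aS,7S,9aS)-7-bromo-3,4-epoxy-3,6,6,9a-tetramethyl-2-methylidenedecahydro-1-benzoxepine | CC1(C)[C@@H](Br)CC[C@]2(C)OC(=C)[C@]3(C)O[C@@H]3C[C@@H]12
F2 | step 15 | (3R,4R,5aS,7S,9aS)-7-bromo-2-(bromomethylidene)-3,4-epoxy-3,6,6,9a-tetramethyldecahydro-1-benzoxepine, mixture of alkene isomers | CC1(C)[C@@H](Br)CC[C@]2(C)OC(=CBr)[C@]3(C)O[C@@H]3C[C@@H]12
F3 | step 16 | [(E)-bromo{(3R,4R,5aS,7S,9aS)-7-bromo-3,4-epoxy-3,6,6,9a-tetramethyloctahydro-1-benzoxepin-2(3H)-ylidene}methyl]magnesium chloride (magnesium cis to O1) | CC1(C)[C@@H](Br)CC[C@]2(C)O/C(=C(/Br)[Mg]Cl)[C@]3(C)O[C@@H]3C[C@@H]12
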